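**Plan**

Ring A is counted in the order of the target SMILES: position 1 carries the prenyloxy group, position 2 is CH, position 3 a hydroxyl, position 4 the bridging CH2, position 5 a hydroxyl and position 6 the benzoyl group.
The retrosynthesis cuts first the bond from the bridging CH2 to the trione ring, then the bond from position 4 to that carbon, and last, in one operation, the C–O bond at position 5 and the aryl–acyl bond at position 6.
The double cut is possible because the hydroxyl carbon (position 5) and the benzoyl carbon (position 6) are neighbours and position 6 also adjoins the ether carbon (position 1); an aryne across positions 5 and 6, polarised by that alkoxy group, can insert into the C–O bond of benzoic acid with oxygen on position 5 and the acyl carbon on position 6.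
Forward, a mono-MOM phloroglucinol is bis-carbamoylated, silylated between the carbamates, unmasked, mono-prenylated and triflated; aryne insertion then gives the benzophenone, which is formylated at position 4 and freed of its MOM group.
The 2-isobutyryl-4,4-dimethyl trione (two steps from phloroglucinol) is joined last by reductive alkylation with the aldehyde; no ring is formed anywhere, both six-membered rings coming from phloroglucinol-type starting materials.
The target has no stereocentre and no stereogenic double bond, so no stereochemistry has to be set.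

Key step: step 8

Remark: the trione ring is written throughout as the enol tautomer of the target SMILES (the tautomers interconvert freely), and 3,5-bis(benzyloxy)phenol is taken as a commercial compound so that the single MOM group can be placed without a statistical protection.

**Route**

Step 1
Reactants: 1 3,5-bis(benzyloxy)phenol
Product: 2 1,3-bis(benzyloxy)-5-(methoxymethoxy)benzene
Conditions: MOMCl, i-Pr2NEt, CH2Cl2, 0 °C to rt
Reagents that add atoms: chloromethyl methyl ether, COCCl
Why: O-Alkylation of the only free phenol with the α-chloro ether under amine base (Williamson-type acetal formation) should be clean since no other nucleophilic site is present.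

Step 2
Reactants: 2 1,3-bis(benzyloxy)-5-(methoxymethoxy)benzene
Product: 3 5-(methoxymethoxy)benzene-1,3-diol
Conditions: hydrogen (1 atm), 10% Pd/C, EtOAc/MeOH, rt
Reagents that add atoms: none
Why: Catalytic hydrogenolysis of the two benzyl aryl ethers over palladium leaves the MOM acetal intact under neutral conditions and so delivers the mono-protected triol without a statistical protection.

Step 3
Reactants: 3 5-(methoxymethoxy)benzene-1,3-diol
Product: 4 5-(methoxymethoxy)-1,3-phenylene bis(N,N-diethylcarbamate)
Conditions: ClCONEt2, K2CO3, MeCN, reflux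
Reagents that add atoms: N,N-diethylcarbamoyl chloride, CCN(CC)C(Cl)=O
Why: O-Carbamoylation of both phenols with the carbamoyl chloride and carbonate base is routine and installs the two strongest oxygen-based directing groups for the metalation.

Step 4
Reactants: 4 5-(methoxymethoxy)-1,3-phenylene bis(N,N-diethylcarbamate)
Product: 6 5-(methoxymethoxy)-2-(trimethylsilyl)-1,3-phenylene bis(N,N-diethylcarbamate), via 2-lithio bis(carbamate) 5 (not isolated)
Conditions: s-BuLi, TMEDA, THF, −78 °C; then TMSCl, −78 °C to rt
Reagents that add atoms: chlorotrimethylsilane, C[Si](C)(C)Cl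
Why: Directed ortho-metalation should take place at the ring carbon flanked by both O-carbamates, the kinetically most acidic site because the carbamate outranks the MOM ether as a director and two of them cooperate, and the aryllithium is silylated at −78 °C before an anionic Fries shift can set in.

Step 5
Reactants: 6 5-(methoxymethoxy)-2-(trimethylsilyl)-1,3-phenylene bis(N,N-diethylcarbamate)
Product: 7 5-(methoxymethoxy)-2-(trimethylsilyl)benzene-1,3-diol
Conditions: LiAlH4, THF, 0 °C to reflux; aq. potassium sodium tartrate work-up
Reagents that add atoms: none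
Why: Hydride cleavage of aryl N,N-diethylcarbamates with LiAlH4 frees both phenols under basic conditions that spare the acid-sensitive aryl–silicon bond and the MOM acetal, provided the work-up stays neutral.

Step 6
Reactants: 7 5-(methoxymethoxy)-2-(trimethylsilyl)benzene-1,3-diol; 8 prenyl bromide (1-bromo-3-methylbut-2-ene)
Product: 9 5-(methoxymethoxy)-3-(3-methylbut-2-enyloxy)-2-(trimethylsilyl)phenol
Conditions: K2CO3, acetone, rt (bromide 8 as limiting reagent)
Reagents that add atoms: none
Why: Williamson etherification with the bromide as limiting reagent should give mainly the mono-ether (the two phenols are equivalent, so the distribution is statistical and recovered diol 7 is recycled), and carbonate in acetone favours O- over C-alkylation.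

Step 7
Reactants: 9 5-(methoxymethoxy)-3-(3-methylbut-2-enyloxy)-2-(trimethylsilyl)phenol
Product: 10 5-(methoxymethoxy)-3-(3-methylbut-2-enyloxy)-2-(trimethylsilyl)phenyl trifluoromethanesulfonate
Conditions: PhNTf2, DBU, MeCN, rt to 40 °C
Reagents that add atoms: N-phenyl-bis(trifluoromethanesulfonimide), O=S(=O)(N(c1ccccc1)S(=O)(=O)C(F)(F)F)C(F)(F)F
Why: Triflation of the hindered ortho-silyl phenol with PhNTf2 and an amidine base is the usual last step in making ortho-silylaryl triflate aryne precursors and avoids the strong acid that triflic anhydride would set free next to the electron-rich aryl silane.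

Step 8
Reactants: 10 5-(methoxymethoxy)-3-(3-methylbut-2-enyloxy)-2-(trimethylsilyl)phenyl trifluoromethanesulfonate; 11 benzoic acid
Product: 14 [2-hydroxy-4-(methoxymethoxy)-6-(3-methylbut-2-enyloxy)phenyl](phenyl)methanone, via aryne 12 (not isolated), via ortho-benzoyloxyaryl cesium 13 (not isolated)
Conditions: CsF, THF, 125 °C (sealed tube); aq. NH4Cl work-up
Reagents that add atoms: none
Why: Fluoride attacks silicon and triflate leaves from the neighbouring carbon, giving aryne 12 with the triple bond between positions 5 and 6 of ring A; cesium benzoate adds through oxygen at position 5, the aryl anion 13 at position 6 attacks the carbonyl of its own ortho-benzoyloxy group through a four-membered transition state, and collapse of that adduct leaves the ketone at position 6 and the phenoxide at position 5, which is protonated on work-up. The closest known reaction type is the intermolecular insertion of arynes from ortho-silylaryl triflates into the C–O bond of carboxylic acids, which gives ortho-hydroxyaryl ketones at elevated temperature. No ring is closed (the four-membered species is only a transition state) and no stereocentre is formed. The step needs regioselective addition: the alkoxy group at position 1 withdraws inductively and distorts the aryne so that position 5 is the more linear, more electrophilic terminus and the negative charge develops at position 6 next to the C–O bond, which puts the benzoate oxygen on position 5 and the acyl group on position 6. It also needs acyl transfer to outrun protonation of the anion (which would stop at the aryl benzoate); the high temperature, near-stoichiometric acid and the absence of other proton sources should secure this, and the MOM and prenyl ethers are inert to CsF.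

Step 9
Reactants: 14 [2-hydroxy-4-(methoxymethoxy)-6-(3-methylbut-2-enyloxy)phenyl](phenyl)methanone
Product: 16 3-benzoyl-2-hydroxy-6-(methoxymethoxy)-4-(3-methylbut-2-enyloxy)benzaldehyde, via hydroxymethyl intermediate 15 (not isolated)
Conditions: MgCl2, Et3N, (CH2O)n, MeCN, reflux; aq. NH4Cl work-up
Reagents that add atoms: formaldehyde (as paraformaldehyde), C=O
Why: Magnesium-mediated ortho-formylation (Casnati–Skattebøl reaction) delivers formaldehyde from the chloromagnesium phenoxide of the position 5 hydroxyl to its only free ortho carbon, position 4, through a six-membered transition state, and a second formaldehyde oxidises the benzylic alkoxide 15 by hydride transfer, so position 2 (para to the phenol) stays untouched.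

Step 10
Reactants: 16 3-benzoyl-2-hydroxy-6-(methoxymethoxy)-4-(3-methylbut-2-enyloxy)benzaldehyde
Product: 17 3-benzoyl-2,6-dihydroxy-4-(3-methylbut-2-enyloxy)benzaldehyde
Conditions: HCl (cat.), MeOH/THF, rt
Reagents that add atoms: none
Why: Acid-catalysed acetal exchange with methanol removes the MOM group, which on a phenol oxygen ortho to the formyl group is cleaved under conditions mild enough for the prenyl ether, and doing this at the aldehyde stage keeps acid away from the finished dimer.

Step 11
Reactants: 18 phloroglucinol; 19 isobutyryl chloride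
Product: 20 2-methyl-1-(2,4,6-trihydroxyphenyl)propan-1-one
Conditions: AlCl3, PhNO2/CH2Cl2, 0 °C to 40 °C
Reagents that add atoms: none
Why: Friedel–Crafts acylation of phloroglucinol stops after one acyl group because the ketone, chelated to AlCl3 and to the flanking phenols, deactivates the ring.

Step 12
Reactants: 20 2-methyl-1-(2,4,6-trihydroxyphenyl)propan-1-one
Product: 21 3,5-dihydroxy-6,6-dimethyl-2-(2-methylpropanoyl)cyclohexa-2,4-dien-1-one (isobutyrylfilicinic acid)
Conditions: NaOMe, MeI, MeOH, 0 °C to rt
Reagents that add atoms: iodomethane, CI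
Why: Dearomatising double C-methylation of the acylphloroglucinol as its phenoxide, the established entry to acylfilicinic acids, should give the gem-dimethyl trione when the iodide is held near two equivalents, mono- and over-methylated congeners being removed by chromatography.

Step 13
Reactants: 17 3-benzoyl-2,6-dihydroxy-4-(3-methylbut-2-enyloxy)benzaldehyde; 21 isobutyrylfilicinic acid
Product: 23 sarothralin, via Knoevenagel alkylidene 22 (not isolated)
Conditions: L-proline (cat.), Hantzsch ester, CH2Cl2, rt
Reagents that add atoms: none
Why: Three-component reductive alkylation: proline-catalysed Knoevenagel condensation of the aldehyde with the acidic ring carbon of 21 gives alkylidene 22, an electron-poor alkene that is reduced at once by conjugate hydride transfer from the Hantzsch ester, which does not touch the free aldehyde and outruns the addition of a second trione.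

**Compound list**

1 | 3,5-bis(benzyloxy)phenol | Oc1cc(OCc2ccccc2)cc(OCc2ccccc2)c1 | starting material
2 | 1,3-bis(benzyloxy)-5-(methoxymethoxy)benzene | COCOc1cc(OCc2ccccc2)cc(OCc2ccccc2)c1 | intermediate
3 | 5-(methoxymethoxy)benzene-1,3-diol | COCOc1cc(O)cc(O)c1 | intermediate
4 | 5-(methoxymethoxy)-1,3-phenylene bis(N,N-diethylcarbamate) | CCN(CC)C(=O)Oc1cc(OCOC)cc(OC(=O)N(CC)CC)c1 | intermediate
5 | 2-lithio-5-(methoxymethoxy)-1,3-phenylene bis(N,N-diethylcarbamate) (not isolated) | CCN(CC)C(=O)Oc1cc(OCOC)cc(OC(=O)N(CC)CC)c1[Li] | intermediate
6 | 5-(methoxymethoxy)-2-(trimethylsilyl)-1,3-phenylene bis(N,N-diethylcarbamate) | CCN(CC)C(=O)Oc1cc(OCOC)cc(OC(=O)N(CC)CC)c1[Si](C)(C)C | intermediate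
7 | 5-(methoxymethoxy)-2-(trimethylsilyl)benzene-1,3-diol | COCOc1cc(O)c([Si](C)(C)C)c(O)c1 | intermediate
8 | prenyl bromide (1-bromo-3-methylbut-2-ene) | CC(C)=CCBr | starting material
9 | 5-(methoxymethoxy)-3-(3-methylbut-2-enyloxy)-2-(trimethylsilyl)phenol | CC(C)=CCOc1cc(OCOC)cc(O)c1[Si](C)(C)C | intermediate
10 | 5-(methoxymethoxy)-3-(3-methylbut-2-enyloxy)-2-(trimethylsilyl)phenyl trifluoromethanesulfonate | CC(C)=CCOc1cc(OCOC)cc(OS(=O)(=O)C(F)(F)F)c1[Si](C)(C)C | intermediate
11 | benzoic acid | OC(=O)c1ccccc1 | starting material
12 | 5-(methoxymethoxy)-3-(3-methylbut-2-enyloxy)benzyne, triple bond between positions 5 and 6 of ring A (not isolated) | CC(C)=CCOC1=CC(OCOC)=CC#C1 | intermediate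
13 | [2-(benzoyloxy)-4-(methoxymethoxy)-6-(3-methylbut-2-enyloxy)phenyl]cesium (not isolated) | CC(C)=CCOc1cc(OCOC)cc(OC(=O)c2ccccc2)c1[Cs] | intermediate
14 | [2-hydroxy-4-(methoxymethoxy)-6-(3-methylbut-2-enyloxy)phenyl](phenyl)methanone | CC(C)=CCOc1cc(OCOC)cc(O)c1C(=O)c1ccccc1 | intermediate
15 | [2-hydroxy-3-(hydroxymethyl)-4-(methoxymethoxy)-6-(3-methylbut-2-enyloxy)phenyl](phenyl)methanone, present as its chloromagnesium alkoxide (not isolated) | CC(C)=CCOc1cc(OCOC)c(CO)c(O)c1C(=O)c1ccccc1 | intermediate
16 | 3-benzoyl-2-hydroxy-6-(methoxymethoxy)-4-(3-methylbut-2-enyloxy)benzaldehyde | CC(C)=CCOc1cc(OCOC)c(C=O)c(O)c1C(=O)c1ccccc1 | intermediate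
17 | 3-benzoyl-2,6-dihydroxy-4-(3-methylbut-2-enyloxy)benzaldehyde | CC(C)=CCOc1cc(O)c(C=O)c(O)c1C(=O)c1ccccc1 | intermediate
18 | phloroglucinol (benzene-1,3,5-triol) | Oc1cc(O)cc(O)c1 | starting material
19 | isobutyryl chloride (2-methylpropanoyl chloride) | CC(C)C(Cl)=O | starting material
20 | 2-methyl-1-(2,4,6-trihydroxyphenyl)propan-1-one | CC(C)C(=O)c1c(O)cc(O)cc1O | intermediate
21 | 3,5-dihydroxy-6,6-dimethyl-2-(2-methylpropanoyl)cyclohexa-2,4-dien-1-one (isobutyrylfilicinic acid) | CC(C)C(=O)C1=C(O)C=C(O)C(C)(C)C1=O | intermediate
22 | 6-{[3-benzoyl-2,6-dihydroxy-4-(3-methylbut-2-enyloxy)phenyl]methylidene}-5-hydroxy-2,2-dimethyl-4-(2-methylpropanoyl)cyclohex-4-ene-1,3-dione, alkene geometry not fixed, either isomer is reduced to the same product (not isolated) | CC(C)=CCOc1cc(O)c(C=C2C(=O)C(C)(C)C(=O)C(C(=O)C(C)C)=C2O)c(O)c1C(=O)c1ccccc1 | intermediate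
23 | sarothralin, 4-{[3-benzoyl-2,6-dihydroxy-4-(3-methylbut-2-enyloxy)phenyl]methyl}-3,5-dihydroxy-6,6-dimethyl-2-(2-methylpropanoyl)cyclohexa-2,4-dien-1-one (achiral) | CC(C)=CCOc1cc(O)c(CC2=C(O)C(C)(C)C(=O)C(C(=O)C(C)C)=C2O)c(O)c1C(=O)c1ccccc1 | target

**Totals**

Total step count: 13 (steps 1–10 for ring A, steps 11–12 for the trione, step 13 for the union).
Longest linear sequence: 11 steps (steps 1–10 and 13).

**Three steps most likely to fail**

Step 8. The aryne may be intercepted by the double bond of the neighbouring prenyl ether before benzoate adds (intramolecular ene reaction, with position 6 of ring A bonding to the alkene CH and a methyl hydrogen passing to position 5), or the prenyl ether may begin a sigmatropic shift at 125 °C. The fallback removes the ene-competent side chain from the aryne and sets out from diol 7. Mono-O-alkylation with allyl bromide (K2CO3, acetone) should give 5-(methoxymethoxy)-3-(prop-2-enyloxy)-2-(trimethylsilyl)phenol F1, and triflation (PhNTf2, DBU, MeCN) the corresponding 5-(methoxymethoxy)-3-(prop-2-enyloxy)-2-(trimethylsilyl)phenyl trifluoromethanesulfonate F2. The same CsF/benzoic acid insertion (THF, 125 °C) should then give [2-hydroxy-4-(methoxymethoxy)-6-(prop-2-enyloxy)phenyl](phenyl)methanone F3, since the allyl ether lacks the methyl hydrogens that the ene pathway needs. Olefin cross-metathesis of F3 with 2-methylbut-2-ene (second-generation Grubbs catalyst, RuCl2(=CHPh)(H2IMes)(PCy3), CH2Cl2, 40 °C) should turn the allyl into the prenyl ether, which comes back to the route at 14.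

Step 13. The condensation may stall because the aldehyde carbonyl is hydrogen-bonded on both sides and crowded, or the alkylidene may close onto a neighbouring phenol oxygen before hydride transfer. The fallback makes ring A the electrophile in a stable, isolable form and sets out from aldehyde 17. Reductive amination with dimethylamine (Me2NH, NaBH(OAc)3, 1,2-dichloroethane, rt) should give the phenolic Mannich base {3-[(dimethylamino)methyl]-2,4-dihydroxy-6-(3-methylbut-2-enyloxy)phenyl}(phenyl)methanone F4. Heating F4 with trione 21 (toluene, 90 °C) should expel dimethylamine to form the ortho-quinone methide, which the acidic ring carbon of 21 traps by Michael addition; this comes back to the route at 23.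

Step 6. Alkylation may not stop after the first of two equivalent phenols, and the electron-rich ring may be alkylated on carbon. The fallback tells the two oxygens apart before silicon is introduced and sets out from diol 3. Carbamoylation with a deficit of ClCONEt2 (K2CO3, MeCN) should give 3-hydroxy-5-(methoxymethoxy)phenyl N,N-diethylcarbamate F5, the bis-carbamate formed alongside being 4, which feeds step 4. Isopropyl isocyanate (Et3N cat., CH2Cl2) should convert the remaining phenol into 3-(diethylcarbamoyloxy)-5-(methoxymethoxy)phenyl N-(propan-2-yl)carbamate F6. In one flask, TBSOTf and TMEDA (Et2O, 0 °C) should mask the N–H group as 3-(diethylcarbamoyloxy)-5-(methoxymethoxy)phenyl N-[tert-butyl(dimethyl)silyl]-N-(propan-2-yl)carbamate F7 (not isolated). s-BuLi/TMEDA (−78 °C) followed by TMSCl should silylate the carbon between the two carbamates to give 3-(diethylcarbamoyloxy)-5-(methoxymethoxy)-2-(trimethylsilyl)phenyl N-[tert-butyl(dimethyl)silyl]-N-(propan-2-yl)carbamate F8 (not isolated). Mild aqueous work-up then hydrolyses the labile N–Si bond and leaves 3-(diethylcarbamoyloxy)-5-(methoxymethoxy)-2-(trimethylsilyl)phenyl N-(propan-2-yl)carbamate F9. DBU/Et2NH (MeCN, 40 °C) should remove only the N–H carbamate, by elimination to isopropyl isocyanate, a path closed to the N,N-diethylcarbamate, and give 3-hydroxy-5-(methoxymethoxy)-2-(trimethylsilyl)phenyl N,N-diethylcarbamate F10. Prenylation with 8 (K2CO3, acetone) should then give 5-(methoxymethoxy)-3-(3-methylbut-2-enyloxy)-2-(trimethylsilyl)phenyl N,N-diethylcarbamate F11, and LiAlH4 (THF) cleaves the last carbamate, which comes back to the route at 9.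

**Further compounds**

F1 | step 8 | 5-(methoxymethoxy)-3-(prop-2-enyloxy)-2-(trimethylsilyl)phenol | C=CCOc1cc(OCOC)cc(O)c1[Si](C)(C)C
F2 | step 8 | 5-(methoxymethoxy)-3-(prop-2-enyloxy)-2-(trimethylsilyl)phenyl trifluoromethanesulfonate | C=CCOc1cc(OCOC)cc(OS(=O)(=O)C(F)(F)F)c1[Si](C)(C)C
F3 | step 8 | [2-hydroxy-4-(methoxymethoxy)-6-(prop-2-enyloxy)phenyl](phenyl)methanone | C=CCOc1cc(OCOC)cc(O)c1C(=O)c1ccccc1
F4 | step 13 | {3-[(dimethylamino)methyl]-2,4-dihydroxy-6-(3-methylbut-2-enyloxy)phenyl}(phenyl)methanone | CC(C)=CCOc1cc(O)c(CN(C)C)c(O)c1C(=O)c1ccccc1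
F5 | step 6 | 3-hydroxy-5-(methoxymethoxy)phenyl N,N-diethylcarbamate | CCN(CC)C(=O)Oc1cc(O)cc(OCOC)c1
F6 | step 6 | 3-(diethylcarbamoyloxy)-5-(methoxymethoxy)phenyl N-(propan-2-yl)carbamate | CCN(CC)C(=O)Oc1cc(OCOC)cc(OC(=O)NC(C)C)c1
F7 | step 6 | 3-(diethylcarbamoyloxy)-5-(methoxymethoxy)phenyl N-[tert-butyl(dimethyl)silyl]-N-(propan-2-yl)carbamate | CCN(CC)C(=O)Oc1cc(OCOC)cc(OC(=O)N(C(C)C)[Si](C)(C)C(C)(C)C)c1
F8 | step 6 | 3-(diethylcarbamoyloxy)-5-(methoxymethoxy)-2-(trimethylsilyl)phenyl N-[tert-butyl(dimethyl)silyl]-N-(propan-2-yl)carbamate | CCN(CC)C(=O)Oc1cc(OCOC)cc(OC(=O)N(C(C)C)[Si](C)(C)C(C)(C)C)c1[Si](C)(C)C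
F9 | step 6 | 3-(diethylcarbamoyloxy)-5-(methoxymethoxy)-2-(trimethylsilyl)phenyl N-(propan-2-yl)carbamate | CCN(CC)C(=O)Oc1cc(OCOC)cc(OC(=O)NC(C)C)c1[Si](C)(C)C
F10 | step 6 | 3-hydroxy-5-(methoxymethoxy)-2-(trimethylsilyl)phenyl N,N-diethylcarbamate | CCN(CC)C(=O)Oc1cc(OCOC)cc(O)c1[Si](C)(C)C
F11 | step 6 | 5-(methoxymethoxy)-3-(3-methylbut-2-enyloxy)-2-(trimethylsilyl)phenyl N,N-diethylcarbamate | CCN(CC)C(=O)Oc1cc(OCOC)cc(OCC=C(C)C)c1[Si](C)(C)C
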